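**Retrosynthetic overview** (chroman numbering O1, C2, C3, C4, C4a, C5–C8, C8a; ring A is the phloroglucinol-derived benzene ring, ring B the 4-hydroxyphenyl ring)

1. Target 20 ← chalcone 19 by cleavage of three benzyl ethers; the enone C=C comes from a Claisen–Schmidt condensation of C8 methyl ketone 16 with aldehyde 17; the acetyl–C8 bond comes from C8 bromide 13 (aryllithium plus Weinreb amide 14).
2. Pyran ring (O1–C2–C3–C4–C4a–C8a) of 12 ← O1–C2 closure by cyclodehydration of phenol diol 11.
3. Key disconnection: both C2–CH3 bonds. The feature used is C2, a fully substituted ether carbon of the pyran ring carrying O1, two methyl groups and the C3 carbinol; at the lactone oxidation level it is a carbonyl that already holds O1 and C3, so 11 ← (S)-3-hydroxydihydrocoumarin 7 + MeMgBr.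
4. 7 ← enantioselective enolate hydroxylation (C3–O, sets the only stereocenter) of 5 ← benzylation of 4 ← phloroglucinol 1 + acrylic acid 2 (C4–C4a and O1–C2 bonds).
5. Ring order: ring A is bought; the lactone ring is formed in step 1, opened in step 4, and the pyran ring is closed in step 5; ring B arrives intact with 17.

Key step: step 4

Assumption: the (camphorsulfonyl)oxaziridine, made from camphor-10-sulfonic acid, is used as the enantiomer that oxidises the C3 Si face of the ring-constrained lactone enolate and so gives the (S)-alcohol; a trial run shows which one this is.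

**Step 1**
Reactants: 1 phloroglucinol (slight excess); 2 acrylic acid
Product: 4 5,7-dihydroxychroman-2-one, via 3-(2,4,6-trihydroxyphenyl)propanoic acid 3 (not isolated)
Conditions: Amberlyst-15, toluene, reflux (Dean–Stark)
Reagents that add atoms: none
Why: Acid-catalysed Friedel–Crafts conjugate addition (hydroarylation) of the symmetric, threefold-activated arene to the β-carbon of acrylic acid is followed by lactonisation of acid 3 onto an ortho phenol; the symmetry of 1 allows only one regioisomer, and the esterified phenol makes 4 less reactive than 1, which limits a second alkylation.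

**Step 2**
Reactants: 4 5,7-dihydroxychroman-2-one
Product: 5 5,7-bis(benzyloxy)chroman-2-one
Conditions: BnBr (2.3 equiv), K2CO3 (2.5 equiv), DMF, rt
Reagents that add atoms: benzyl bromide, BrCc1ccccc1
Why: Williamson ether synthesis, in which the two phenoxides are O-alkylated in a dipolar aprotic solvent at room temperature, conditions free of hydroxide or alkoxide under which the aryl lactone should stay closed.

**Step 3**
Reactants: 5 5,7-bis(benzyloxy)chroman-2-one
Product: 7 (S)-5,7-bis(benzyloxy)-3-hydroxychroman-2-one, via sodium enolate 6 (not isolated)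
Conditions: NaN(SiMe3)2 (1.1 equiv), THF, −78 °C; then (camphorsulfonyl)oxaziridine (1.3 equiv, antipode giving 3S), −78 °C; AcOH quench at −78 °C; recrystallisation if the enantiomeric purity needs raising
Reagents that add atoms: (camphorsulfonyl)oxaziridine (stereochemistry not shown), CC1(C)C2CCC13CS(=O)(=O)N4OC34C2
Why: Davis asymmetric enolate hydroxylation, in which enolate 6 attacks the oxaziridine oxygen in an SN2-type step and the hemiaminal collapses to the sulfonylimine, the camphor skeleton of the reagent selecting the C3 Si face so that the new C3 stereocenter should be (S) by reagent control, while the hindered imine does not add to the enolate and the cold acidic quench prevents base-induced racemisation.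

**Step 4**
Reactants: 7 (S)-5,7-bis(benzyloxy)-3-hydroxychroman-2-one; 8 methylmagnesium bromide (5 equiv, 3 M in Et2O)
Product: 11 (S)-1-[2,4-bis(benzyloxy)-6-hydroxyphenyl]-3-methylbutane-2,3-diol, via lactone bromomagnesium alkoxide 9 (not isolated), via methyl ketone bis(bromomagnesium) salt 10 (not isolated)
Conditions: THF, −40 °C to rt; then sat. aq NH4Cl, 0 °C
Reagents that add atoms: none
Why: The first equivalent of MeMgBr deprotonates the C3 hydroxyl to alkoxide 9, the second adds to the aryl-ester carbonyl C2 and the tetrahedral adduct collapses with loss of the O1 phenoxide to methyl ketone 10, and the third adds to that ketone, so both C2–CH3 bonds and the fully substituted C2 are formed in one flask. This is the classical double Grignard addition to an ester, here to a dihydrocoumarin, the standard entry to 2,2-dimethylchromans after cyclodehydration. No ring is closed (the lactone is opened and O1 is released as the one unprotected phenol that later re-closes the pyran ring) and no stereocenter is created. The selectivity needed is complete double addition with retention of the (S)-configuration at C3: the magnesium alkoxide at C3 makes removal of the C3 proton unfavourable in both the lactone and the α-alkoxy ketone, and chelation of that ketone by the neighbouring alkoxide activates it so that it should not accumulate. The benzyl ethers and ring A are inert to the reagent.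

**Step 5**
Reactants: 11 (S)-1-[2,4-bis(benzyloxy)-6-hydroxyphenyl]-3-methylbutane-2,3-diol
Product: 12 (S)-5,7-bis(benzyloxy)-2,2-dimethylchroman-3-ol
Conditions: p-TsOH·H2O (10 mol %), toluene, 60 °C
Reagents that add atoms: none
Why: Acid-catalysed cyclodehydration (intramolecular SN1 etherification), in which the tertiary carbinol ionises in preference to the secondary one and the only free phenol (the former O1) captures the tertiary cation in a six-membered ring closure, so the C3–O bond is never broken and the (S)-configuration is kept.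

**Step 6**
Reactants: 12 (S)-5,7-bis(benzyloxy)-2,2-dimethylchroman-3-ol
Product: 13 (S)-5,7-bis(benzyloxy)-8-bromo-2,2-dimethylchroman-3-ol
Conditions: NBS (1.0 equiv), CH2Cl2, −78 to −40 °C
Reagents that add atoms: N-bromosuccinimide, O=C1CCC(=O)N1Br
Why: Electrophilic aromatic bromination of the threefold-activated ring A, which should take place at C8 (flanked by the tied-back ring oxygen O1 and one benzyloxy group) in preference to C6 (between two benzyloxy groups), the selectivity known for 5,7-di-O-benzylflavan-3-ols.

**Step 7**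
Reactants: 13 (S)-5,7-bis(benzyloxy)-8-bromo-2,2-dimethylchroman-3-ol; 14 N-methoxy-N-methylacetamide
Product: 16 1-[(S)-5,7-bis(benzyloxy)-3-hydroxy-2,2-dimethylchroman-8-yl]ethanone, via dilithio species 15 (not isolated)
Conditions: n-BuLi (2.2 equiv), THF, −78 °C; then 14, −78 to 0 °C; sat. aq NH4Cl
Reagents that add atoms: none
Why: O–H deprotonation and bromine–lithium exchange give the C8 aryllithium 15, whose addition to Weinreb amide 14 stops at the chelated tetrahedral adduct and releases the methyl ketone only on work-up (Weinreb ketone synthesis), so no tertiary alcohol forms and the benzyl ethers are untouched at −78 °C.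

**Step 8**
Reactants: 16 1-[(S)-5,7-bis(benzyloxy)-3-hydroxy-2,2-dimethylchroman-8-yl]ethanone; 17 4-(benzyloxy)benzaldehyde
Product: 19 (E)-1-[(S)-5,7-bis(benzyloxy)-3-hydroxy-2,2-dimethylchroman-8-yl]-3-[4-(benzyloxy)phenyl]prop-2-en-1-one, via β-hydroxy ketone 18 (not isolated)
Conditions: KOH (50% aq), EtOH–THF, rt
Reagents that add atoms: none
Why: Claisen–Schmidt condensation, in which the methyl ketone (the only enolisable partner) adds to the non-enolisable aldehyde and aldol 18 dehydrates by an E1cB path to the thermodynamically favoured (E)-enone; with both ring-A phenols still benzylated no flavanone can form.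

**Step 9**
Reactants: 19 (E)-1-[(S)-5,7-bis(benzyloxy)-3-hydroxy-2,2-dimethylchroman-8-yl]-3-[4-(benzyloxy)phenyl]prop-2-en-1-one
Product: 20 (E)-1-[(3S)-3,5,7-trihydroxy-2,2-dimethylchroman-8-yl]-3-(4-hydroxyphenyl)prop-2-en-1-one
Conditions: BCl3 (1 M in CH2Cl2, 6 equiv), pentamethylbenzene (10 equiv), CH2Cl2, −78 °C; then MeOH, −78 °C to rt
Reagents that add atoms: none
Why: Lewis-acid ether cleavage, in which BCl3 coordinates each benzyl ether oxygen and the benzyl cation is intercepted by pentamethylbenzene (Friedel–Crafts benzylation of the scavenger), so all three benzyl groups should be removed at −78 °C without reducing or alkylating the enone, as hydrogenolysis would; the C3 stereocenter is not involved.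

**Compound list**

1 | phloroglucinol | Oc1cc(O)cc(O)c1 | starting material
2 | acrylic acid | C=CC(=O)O | starting material
3 | 3-(2,4,6-trihydroxyphenyl)propanoic acid | OC(=O)CCc1c(O)cc(O)cc1O | intermediate (not isolated)
4 | 5,7-dihydroxychroman-2-one | O=C1CCc2c(O)cc(O)cc2O1 | intermediate
5 | 5,7-bis(benzyloxy)chroman-2-one | O=C1CCc2c(OCc3ccccc3)cc(OCc3ccccc3)cc2O1 | intermediate
6 | sodium enolate of 5 (sodium 5,7-bis(benzyloxy)-4H-chromen-2-olate) | [Na+].[O-]C1=CCc2c(OCc3ccccc3)cc(OCc3ccccc3)cc2O1 | intermediate (not isolated)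
7 | (S)-5,7-bis(benzyloxy)-3-hydroxychroman-2-one | O=C1Oc2cc(OCc3ccccc3)cc(OCc3ccccc3)c2C[C@@H]1O | intermediate
8 | methylmagnesium bromide | C[Mg]Br | starting material
9 | bromomagnesium C3-alkoxide of 7 | O=C1Oc2cc(OCc3ccccc3)cc(OCc3ccccc3)c2C[C@@H]1O[Mg]Br | intermediate (not isolated)
10 | (S)-4-[2,4-bis(benzyloxy)-6-hydroxyphenyl]-3-hydroxybutan-2-one as its bis(bromomagnesium) salt | CC(=O)[C@@H](O[Mg]Br)Cc1c(O[Mg]Br)cc(OCc2ccccc2)cc1OCc1ccccc1 | intermediate (not isolated)
11 | (S)-1-[2,4-bis(benzyloxy)-6-hydroxyphenyl]-3-methylbutane-2,3-diol | CC(C)(O)[C@@H](O)Cc1c(O)cc(OCc2ccccc2)cc1OCc1ccccc1 | intermediate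
12 | (S)-5,7-bis(benzyloxy)-2,2-dimethylchroman-3-ol | CC1(C)Oc2cc(OCc3ccccc3)cc(OCc3ccccc3)c2C[C@@H]1O | intermediate
13 | (S)-5,7-bis(benzyloxy)-8-bromo-2,2-dimethylchroman-3-ol | CC1(C)Oc2c(Br)c(OCc3ccccc3)cc(OCc3ccccc3)c2C[C@@H]1O | intermediate
14 | N-methoxy-N-methylacetamide | CON(C)C(C)=O | starting material
15 | (S)-5,7-bis(benzyloxy)-8-lithio-2,2-dimethylchroman-3-ol lithium alkoxide (dilithio species) | CC1(C)Oc2c([Li])c(OCc3ccccc3)cc(OCc3ccccc3)c2C[C@@H]1O[Li] | intermediate (not isolated)
16 | 1-[(S)-5,7-bis(benzyloxy)-3-hydroxy-2,2-dimethylchroman-8-yl]ethanone | CC1(C)Oc2c(C(C)=O)c(OCc3ccccc3)cc(OCc3ccccc3)c2C[C@@H]1O | intermediate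
17 | 4-(benzyloxy)benzaldehyde | O=Cc1ccc(OCc2ccccc2)cc1 | starting material
18 | 1-[(S)-5,7-bis(benzyloxy)-3-hydroxy-2,2-dimethylchroman-8-yl]-3-[4-(benzyloxy)phenyl]-3-hydroxypropan-1-one (both epimers at the new carbinol) | CC1(C)Oc2c(C(=O)CC(O)c3ccc(OCc4ccccc4)cc3)c(OCc3ccccc3)cc(OCc3ccccc3)c2C[C@@H]1O | intermediate (not isolated)
19 | (E)-1-[(S)-5,7-bis(benzyloxy)-3-hydroxy-2,2-dimethylchroman-8-yl]-3-[4-(benzyloxy)phenyl]prop-2-en-1-one | CC1(C)Oc2c(C(=O)/C=C/c3ccc(OCc4ccccc4)cc3)c(OCc3ccccc3)cc(OCc3ccccc3)c2C[C@@H]1O | intermediate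
20 | (E)-1-[(3S)-3,5,7-trihydroxy-2,2-dimethylchroman-8-yl]-3-(4-hydroxyphenyl)prop-2-en-1-one | CC1(C)Oc2c(c(O)cc(O)c2C(=O)/C=C/c2ccc(O)cc2)C[C@@H]1O | target

**Totals**

Total step count: 9. Longest linear sequence: 9 steps (from phloroglucinol; 2, 8, 14 and 17 are bought).

**Steps most likely to fail**

1. Step 3. The oxygen transfer may discriminate poorly between the two faces of an unsubstituted lactone enolate, and the α-hydroxy lactone may racemise if it stays in contact with base. The fallback replaces reagent control by auxiliary control; it sets out from 5 and comes back at 7.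
 - Lactone 5 is opened by the lithium salt of (S)-4-benzyloxazolidin-2-one (n-BuLi, THF, −78 to 0 °C), an N-acylation by an aryl ester, and the phenoxide released is silylated in the same flask with TBSCl. This should give (S)-4-benzyl-3-{3-[2,4-bis(benzyloxy)-6-(tert-butyldimethylsilyloxy)phenyl]propanoyl}oxazolidin-2-one F1.
 - Its chelated (Z)-sodium enolate (NaN(SiMe3)2, THF, −78 °C) is hydroxylated with racemic 2-(phenylsulfonyl)-3-phenyloxaziridine on the face opposite the benzyl group of the auxiliary. This should give (S)-4-benzyl-3-{(S)-3-[2,4-bis(benzyloxy)-6-(tert-butyldimethylsilyloxy)phenyl]-2-hydroxypropanoyl}oxazolidin-2-one F2.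
 - HF·pyridine in THF removes the silyl ether to give (S)-4-benzyl-3-{(S)-3-[2,4-bis(benzyloxy)-6-hydroxyphenyl]-2-hydroxypropanoyl}oxazolidin-2-one F3.
 - A catalytic amount of Et3N in CH2Cl2 should then close the phenol onto the activated imide carbonyl with release of the auxiliary, giving 7.

2. Step 6. Bromination may also take place at C6, or twice, so that the acetyl group ends up on the wrong ring-A carbon. The fallback places the C8 carbon before ring closure, ortho to the only free phenol; it sets out from 11 and comes back at 16.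
 - Magnesium-mediated ortho-formylation of phenol 11 (MgCl2, Et3N, paraformaldehyde, MeCN, reflux; Casnati–Skattebøl reaction) delivers the formyl group only ortho to a free phenolic OH. It should give 4,6-bis(benzyloxy)-3-[(2S)-2,3-dihydroxy-3-methylbutyl]-2-hydroxybenzaldehyde F4.
 - The acid cyclodehydration of step 5 then closes the pyran ring to (3S)-5,7-bis(benzyloxy)-3-hydroxy-2,2-dimethylchroman-8-carbaldehyde F5, in which the formyl group necessarily sits at C8 next to O1.
 - Excess MeMgBr (THF, 0 °C) should give (3S)-5,7-bis(benzyloxy)-8-(1-hydroxyethyl)-2,2-dimethylchroman-3-ol F6 as a mixture of carbinol epimers.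
 - MnO2 in CH2Cl2 oxidises the benzylic carbinol selectively beside the C3 carbinol and gives 16.

3. Step 9. The Lewis acid may chelate between the C8 carbonyl and O1 and ionise the tertiary O1–C2 bond, or the freed 7-OH may add to the enone (flavanone closure) during the acidic quench. The fallback replaces the benzyl ethers by acid-labile acetals; it sets out from 16 and comes back at 20.
 - Hydrogenolysis of 16 (H2, Pd/C, EtOAc), possible at this stage because no alkene is present, should give 1-[(3S)-3,5,7-trihydroxy-2,2-dimethylchroman-8-yl]ethanone F7.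
 - MOMCl with K2CO3 in acetone protects the non-chelated 5-OH and should give 1-[(3S)-3,7-dihydroxy-5-(methoxymethoxy)-2,2-dimethylchroman-8-yl]ethanone F8.
 - Claisen–Schmidt condensation with commercial 4-(methoxymethoxy)benzaldehyde (KOH, EtOH, rt) should give (E)-1-[(3S)-3,7-dihydroxy-5-(methoxymethoxy)-2,2-dimethylchroman-8-yl]-3-[4-(methoxymethoxy)phenyl]prop-2-en-1-one F9.
 - Brief treatment with dilute HCl in MeOH at rt removes both acetals and gives 20.

**Further compounds**

F1 | step 3 | (S)-4-benzyl-3-{3-[2,4-bis(benzyloxy)-6-(tert-butyldimethylsilyloxy)phenyl]propanoyl}oxazolidin-2-one | O=C(CCc1c(O[Si](C)(C)C(C)(C)C)cc(OCc2ccccc2)cc1OCc1ccccc1)N1[C@@H](Cc2ccccc2)COC1=O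
F2 | step 3 | (S)-4-benzyl-3-{(S)-3-[2,4-bis(benzyloxy)-6-(tert-butyldimethylsilyloxy)phenyl]-2-hydroxypropanoyl}oxazolidin-2-one | O=C([C@@H](O)Cc1c(O[Si](C)(C)C(C)(C)C)cc(OCc2ccccc2)cc1OCc1ccccc1)N1[C@@H](Cc2ccccc2)COC1=O
F3 | step 3 | (S)-4-benzyl-3-{(S)-3-[2,4-bis(benzyloxy)-6-hydroxyphenyl]-2-hydroxypropanoyl}oxazolidin-2-one | O=C([C@@H](O)Cc1c(O)cc(OCc2ccccc2)cc1OCc1ccccc1)N1[C@@H](Cc2ccccc2)COC1=O
F4 | step 6 | 4,6-bis(benzyloxy)-3-[(2S)-2,3-dihydroxy-3-methylbutyl]-2-hydroxybenzaldehyde | CC(C)(O)[C@@H](O)Cc1c(O)c(C=O)c(OCc2ccccc2)cc1OCc1ccccc1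
F5 | step 6 | (3S)-5,7-bis(benzyloxy)-3-hydroxy-2,2-dimethylchroman-8-carbaldehyde | CC1(C)Oc2c(C=O)c(OCc3ccccc3)cc(OCc3ccccc3)c2C[C@@H]1O
F6 | step 6 | (3S)-5,7-bis(benzyloxy)-8-(1-hydroxyethyl)-2,2-dimethylchroman-3-ol | CC1(C)Oc2c(C(C)O)c(OCc3ccccc3)cc(OCc3ccccc3)c2C[C@@H]1O
F7 | step 9 | 1-[(3S)-3,5,7-trihydroxy-2,2-dimethylchroman-8-yl]ethanone | CC1(C)Oc2c(C(C)=O)c(O)cc(O)c2C[C@@H]1O
F8 | step 9 | 1-[(3S)-3,7-dihydroxy-5-(methoxymethoxy)-2,2-dimethylchroman-8-yl]ethanone | CC1(C)Oc2c(C(C)=O)c(O)cc(OCOC)c2C[C@@H]1O
F9 | step 9 | (E)-1-[(3S)-3,7-dihydroxy-5-(methoxymethoxy)-2,2-dimethylchroman-8-yl]-3-[4-(methoxymethoxy)phenyl]prop-2-en-1-one | CC1(C)Oc2c(C(=O)/C=C/c3ccc(OCOC)cc3)c(O)cc(OCOC)c2C[C@@H]1O
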